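**Charge and remainder.** The flask holds each substrate at half of the charge, and an excess of 99% lets the left-handed substrate stand at 0.00503 of the right-handed. With dawn's last right-handed reading of 43.9%, that allows 0.221% of the charge, less than the scatter of 0.5 percentage points, so we reckon to this end instead of reading it.

| flask | left-handed substrate | right-handed substrate | solid reagent | free catalyst | remark | time |
|---|---|---|---|---|---|---|
| dawn | 0.40 M | 0.40 M | 0.84 M | 4 mM | run made earlier |  |
| noon | 0.40 M | 0.40 M | 1.3 M | 4 mM | run made earlier |  |
| autumn | 0.20 M | 0.20 M | 0.60 M | 4 mM | run made earlier |  |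
| flask | 0.40 M | 0.40 M | 0.600 M | 4.0 mM |  | 40 min |

- dawn (time / min: right-handed substrate / %, left-handed substrate / %, left-handed product / %): 3.00: 49.5, 27.9, 21.0; 8.00: 48.4, 10.4, 40.0; 15.0: 46.1, 2.7, 46.6; 25.0: 45.1, 0, 49.4; 30.0: 43.9, 0, 50.2
- noon (time / min: right-handed substrate / %, left-handed substrate / %, left-handed product / %): 3.00: 49.7, 29.1, 21.8; 8.00: 49.1, 10.7, 39.3; 15.0: 45.7, 2.8, 47.6; 25.0: 45.8, 0, 50.2; 30.0: 44.0, 0, 49.7
- autumn (time / min: right-handed substrate / %, left-handed substrate / %, left-handed product / %): 6.00: 49.1, 13.4, 36.4; 12.0: 46.1, 2.7, 46.3; 20.0: 45.2, 0.7, 49.9; 25.0: 44.3, 0.2, 49.1; 30.0: 42.3, 0.2, 50.3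

(each reading ± 0.5 percentage points)

- free catalyst is single-handed; left-handed substrate and right-handed substrate are mirror images of each other, charged as a racemate, each of them at the stated concentration
- as a solid, counted per litre of solution: solid reagent
- the numbers in the tables scatter by 0.5 percentage points (one standard deviation)
- at the start none of the solid reagent is in solution

- whether the excess of right-handed substrate over left-handed substrate among what is left of the two reaches 99% by 40 min (no / yes)
- the highest excess of right-handed substrate over left-handed substrate among what is left of the two up to 40 min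

**Counting halvings.** The bench rule is to count halvings, since the left-handed substrate falls pseudo-first-order in the dawn and noon readings. We carry the clearing half-life, the time in which its fraction of the charge halves, read from dawn as 3.56 min; noon reads 3.55 min. Joining dawn's 27.9% at 3.00 min to the allowed remainder takes 6.98 halvings, so our reckoning reaches the excess at 27.9 min, inside 40 min.

**The border.** The rule assumes a steady supply of reagent, yet this flask has 0.750 of solid reagent per charge against dawn's 1.05. If one solid reagent serves one substrate, which we assume, the fraction of the charge gone at dawn's last right-handed reading with the left-handed substrate down to the allowed remainder, 55.9%, stays below this flask's ratio.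

**The forecast.** The forecast says yes with a top of 99.9%, and calls its one-to-one use of solid reagent “an assumption, not proven”.

**The result.** The flask gives yes, with a top of >99.9%.

    free catalyst + left-handed substrate ⇌ catalyst intermediate A (K = 34.0 L mol⁻¹, k = 3.80 L mol⁻¹ s⁻¹)
    free catalyst + right-handed substrate ⇌ catalyst intermediate B (K = 1.90 L mol⁻¹, k = 150 L mol⁻¹ s⁻¹)
    partner + catalyst intermediate A → free catalyst + left-handed product (k = 9.50 L mol⁻¹ s⁻¹)
    partner + catalyst intermediate B → free catalyst + right-handed product (k = 0.240 L mol⁻¹ s⁻¹)
    2 free catalyst ⇌ resting dimer, settled at all times (K = 1100 L mol⁻¹)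
    solid reagent ⇌ partner, rate k6*(cs6 - [partner]) while solid is left; crystals form when [partner] > cs6 (solubility = 0.180 M, k = 0.0720 s⁻¹)

**Half-life again.** The flask reaches the excess at 25.8 min, with 44.3% of the charge left as right-handed substrate. The carried half-life, taken from the flask's 0.778% of left-handed substrate at 20.0 min, gives 26.4 min. In the autumn run, the same half-life taken from 13.4% at 6.00 min gives 27.1 min, while the reading at 25.0 min is 0.2%.

(All runs were computed with made-up constants; scatter was added.)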